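Readings and results stem from a simulated flask from invented constants; noise was put on by code.

**Late decline.** At the late end of the north run, E (the complex with one ligand exchanged) stands at 16.5% at 2.50 min, down from 33.1% at 0.333 min. That reads as a loss half-life, the time E takes to halve after the burst, of 2.16 min. The south-west run, with half the J concentration, reads 2.22 min, so the decline looks first-order.

| flask | J | L | remark | time |
|---|---|---|---|---|
| south-west | 0.29 M | 0.50 equiv | the very flask that is asked about, followed so far |  |
| north | 0.58 M | 0.50 equiv | run made earlier |  |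
| flask | 0.29 M | 0.500 equiv |  | 2.5 min |

south-west run (percent of the J charged)

| time / s | E / % | Z / % |
|---|---|---|
| 10.0 | 33.3 | 0.8 |
| 15.0 | 33.5 | 0.4 |
| 30.0 | 31.1 | 2.7 |
| 80.0 | 23.9 | 0.6 |

north run (percent of the J charged)

| time / min | E / % | Z / % |
|---|---|---|
| 0.333 | 33.1 | 0.8 |
| 0.833 | 29.6 | 2.1 |
| 1.50 | 25.4 | 1.4 |
| 2.50 | 16.5 | 0.9 |

(scatter of a reading: 1 percentage point)

- equivalents of L to J, everything else as given, that leave most E at 2.5 min
- the amount of E then, in percent of the J charged
- the amount of E with the amounts as given

**Two times.** The south-west run reads 33.3% E at 10.0 s and 33.5% at 15.0 s, so within the scatter the readings show the rise of E ended by the first of these times. The half-life is 13.0 times that reading time, so burst and loss can be reckoned apart, by the fraction left.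

**Own reckoning.** From the south-west reading of 33.5% at 15.0 s, the fraction left at 2.5 min is 48.5%, which gives 16.3% E.

**The forecast.** It gives 16.5%, slightly different from this reckoning, and 21% at 1 equiv, on the grounds: “That points to first-order loss of E”.

**The result.** The flask gives 17.1%, and 1.21 equiv of L leaves the most E, 24.7%.

    J + L → X + E (k = 3.02 /M/s)
    E + L → X + D (k = 1.22 /M/s)
    D + L → X + Z (k = 5.10 /M/s)
    E → G (k = 0.00545 /s)
    L ⇌ Q (K = 14.0, k = 0.0928 /s)

**Earlier reading.** The south-west flask read at 1.0 min has unbound L, the limiting reagent, at 0.067% of its charge, beside 0.0110 M of Q. From 33.5% at 15.0 s, the loss half-life leaves 78.6%, or 26.3% E. That flask holds 26.6%.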